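No flask can hold more open intermediate than the starting material charged, so each answer is what one clock has made and another has not yet cleared.

    partner ⇌ dormant form (K1 = 0.77, k1 = 0.061 min⁻¹, Ea1 = 91.0 kJ mol⁻¹, ΔH1 = −44.0 kJ mol⁻¹)
    partner → second intermediate (k2 = 0.044 min⁻¹, Ea2 = 97.0 kJ mol⁻¹)
    starting material + open intermediate → side product (k3 = 0.24 M⁻¹ min⁻¹, Ea3 = 72.0 kJ mol⁻¹)
    2 open intermediate → homo product (k4 = 0.48 M⁻¹ min⁻¹, Ea4 = 53.0 kJ mol⁻¹)
    open intermediate + second intermediate → target (k5 = 0.36 M⁻¹ min⁻¹, Ea5 = 66.0 kJ mol⁻¹)
    starting material → open intermediate (k6 = 0.057 min⁻¹, Ea6 = 114 kJ mol⁻¹)
    (constants at 70 °C)

| setting | north-west | south | north-east | west |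
|---|---|---|---|---|
| starting material | 0.050 M | 0.050 M | 0.050 M | 0.050 M |
| partner | 0.100 M | 0.100 M | 0.100 M | 0.100 M |
| temperature | 95 °C | 70 °C | 120 °C | 45 °C |
| time | 2.0 h | 2.0 h | 2.0 h | 2.0 h |

- which flask leads in amount of open intermediate, in percent of the starting material charged ("all alike" within 1.5 percentage points) (north-west / south / north-east / west / all alike)
- how much open intermediate is there at the end, in percent of the starting material charged: north-west
- how much open intermediate is there at the end, in percent of the starting material charged: south
- how much open intermediate is there at the end, in percent of the starting material charged: north-east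
- how much open intermediate is there at the end, in percent of the starting material charged: west

- in percentages every species weighs as the starting material in it: one homo product or side product counts as two
- a doubled species enters its step squared and goes two at a time
- constants are those at 70 °C; use the activation energies and enthalpies for any other temperature

I reckon in powers of ten: a first-order constant k acting for a time t takes away kt/2.3 decades, each decade a tenfold fall.

First I take the making step alone, starting material → open intermediate (k6 = 0.057 min⁻¹, Ea6 = 114 kJ mol⁻¹). In west its constant is

0.00247 min⁻¹, so in 2.0 h the starting material loses 0.129 decades, and west makes 25.6% of its charge.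

In south the same step is worth 2.97 decades, so south's charge passes through well within the run.

Next I add partner → second intermediate (k2 = 0.044 min⁻¹, Ea2 = 97.0 kJ mol⁻¹) and open intermediate + second intermediate → target (k5 = 0.36 M⁻¹ min⁻¹, Ea5 = 66.0 kJ mol⁻¹). With second intermediate at concentration c in excess, the open intermediate falls pseudo-first-order at kc, k now being the constant of that step. I carry the clearing decades, the tenfold falls that second intermediate imposes on open intermediate in a time t:

D = kct/2.3

With c at its ceiling, the partner's charge, south has D = 1.88. If one partner is lost per starting material, c ends no lower than cD − cA, where cD and cA are the charges; I call that the floor, though c starts from nothing and has to climb to it. That gives south 0.939.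

Scaling k by its activation energy gives:

west, ceiling: 0.305
north-west, floor: 4.52
north-east, floor: 17.8

Last come 2 open intermediate → homo product (k4 = 0.48 M⁻¹ min⁻¹, Ea4 = 53.0 kJ mol⁻¹) and starting material + open intermediate → side product (k3 = 0.24 M⁻¹ min⁻¹, Ea3 = 72.0 kJ mol⁻¹). The homo step by itself keeps the level under 1/(2kt), k now being its constant, which in west is 74.7% of the charge. Even with west's whole making present from the start, it divides the level by no more than 1.34, so I give it 0.128 decades there. The side step adds 0.0862 decades at most in west.

So I commit to west between 7.75% and 25.6%, and south between 1.32% and 11.5%. North-west stands under 0.00302%, and north-east has still more decades. West leads, and my reckoning stops at these bands.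

The forecast also names west and gives single values where I give bands: west 20% (17% to 23%), south 3.7% (2.5% to 5.5%), north-west <0.001% and north-east 0%. Of the hot flasks it says “the excess second intermediate then removes the open intermediate almost completely”.

West leads with 19.9%, against 4.34% in south, 0% in north-west and 0% in north-east. South's open intermediate goes from 20.6% at 1.00 h to 4.34% at 2.00 h, a fall of 0.676 decades, while the clearing decades for that second hour, at 0.0703 M of second intermediate, come to 0.660. North-west's second hour, at 0.0704 M, is worth 3.18 decades on the 0.0310% standing at 1.00 h, and north-west reads 0% at 2.00 h.

The constants used here are made up; what happens was integrated by code.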